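**Retrosynthetic overview**
1. The ten-membered ring is closed last. C3=C4 and C5=C16 form together from a seco compound (C2 vinyl, C5 ethynyl) by ethene-mediated enyne metathesis and ring closure.
2. The γ-lactone comes just before: C8–C17 by an intramolecular samarium Reformatsky reaction of a C7 2-bromopropanoate. C6–Cl and C7–O come from acylative opening of a trans C6–C7 epoxide.
3. C5–C9 are the five carbons of furfural. Oxidative dearomatisation of the furan unmasks C8=O, C6=C7 and C5H=O in one step, and the C5 aldehyde then becomes the alkyne (C4).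
4. Ring A is m-toluic acid. Birch reduction–methylation makes quaternary C1, the derived cyclohexadienyltitanium forms C9–C10 by SE2′ addition to furfural, OsO4 sets C11/C12, and a catalytic vinylzinc addition makes C2–C3.
5. Order of rings: ring A (from the arene), then the γ-lactone, then the ten-membered ring.

Assumption: briarane numbering (C1–C20) is used for all intermediates and α is the face of ring A that carries C2; the CHBr centre of the 2-bromopropanoyl group is used as a mixture because step 13 destroys it.

**Step 1**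
Reactants: 1 3-methylbenzoic acid
Product: 3 (±)-1,3-dimethylcyclohexa-2,5-diene-1-carboxylic acid, via dilithium dienediolate 2 (not isolated)
Conditions: Li (3.2 equiv), NH3(l)/THF, −78 °C; MeI, −78 °C to rt; aq HCl
Reagents that add atoms: iodomethane, CI
Why: Birch reductive alkylation, in which the carboxylate directs ipso/para reduction so that the ring methyl stays on a double bond (C10=C11), and the dienediolate is C-methylated only at the ipso carbon, creating quaternary C1 (racemic here, the enantiomers are sorted in step 4) and leaving a doubly allylic C12H2 for step 4.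

**Step 2**
Reactants: 3 (±)-1,3-dimethylcyclohexa-2,5-diene-1-carboxylic acid
Product: 4 (±)-(1,3-dimethylcyclohexa-2,5-dien-1-yl)methanol
Conditions: LiAlH4, Et2O, 0 °C to rt
Reagents that add atoms: none
Why: Hydride reduction of the acid to the neopentyl alcohol (C2), which leaves the two isolated olefins and C1 untouched.

**Step 3**
Reactants: 4 (±)-(1,3-dimethylcyclohexa-2,5-dien-1-yl)methanol
Product: 5 (±)-triethylsilyl ether of 4
Conditions: Et3SiCl, imidazole, CH2Cl2, 0 °C
Reagents that add atoms: chlorotriethylsilane, CC[Si](Cl)(CC)CC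
Why: Standard silylation, where the triethylsilyl group survives s-BuLi at −78 °C, makes the C2 arm clearly larger than the C15 methyl, and can later be oxidised off directly (step 7).

**Step 4**
Reactants: 5 (±)-triethylsilyl ether of 4 (2.2 equiv); 6 furfural
Product: 9 (1S,9S,10S)-furyl carbinol diene, via cyclohexadienyllithium 7 (not isolated), via cyclohexadienyltitanium TADDOLate 8 (not isolated)
Conditions: 5, s-BuLi, TMEDA, THF, −78 °C; CpTiCl[(R,R)-TADDOLate] (2.3 equiv), Et2O, −78 °C; 6 (1.0 equiv), −78 °C; aq NH4F; unreacted (R)-5 recovered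
Reagents that add atoms: none
Why: Proposed new method: deprotonation of C12H2 gives a 6,6-disubstituted cyclohexadienyl anion that cannot aromatise, titanium sits on C12 on the face anti to CH2OSiEt3, and furfural is taken up through a closed chair SE2′ transition state at the more nucleophilic methallyl terminus C10 (ring carbon C1 is the Z substituent, hence the 9,10-syn relationship, C9 cis to C15 and a conjugated C11=C12–C13=C14 diene), while the (R,R)-TADDOLate permits only Si-face attack on the aldehyde (9S), a demand that only the (1S)-enantiomer of the racemic reagent can meet on its open face, so C1, C9 and C10 emerge as one isomer, the closest known reaction types being Duthaler–Hafner allyltitanation and the desymmetrising addition of titanated cyclohexa-1,4-dienes to aldehydes.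

**Step 5**
Reactants: 9 (1S,9S,10S)-furyl carbinol diene
Product: 10 (1S,9S,10S,11S,12R)-9,11,12-triol
Conditions: OsO4 (2 mol %), NMO, acetone/H2O, 0 °C
Reagents that add atoms: N-methylmorpholine N-oxide, C[N+]1([O-])CCOCC1; water, O; osmium tetroxide (oxygen carrier), O=[Os](=O)(=O)=O
Why: Upjohn dihydroxylation, in which OsO4 takes the trisubstituted, most electron-rich C11=C12 end of the diene and adds syn from the α face, anti to the bulky C9 branch on the neighbouring C10 and to C15, which sets 11S and 12R as the cis-diol of the target while the furan and the hindered C13=C14 bond react more slowly.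

**Step 6**
Reactants: 10 (1S,9S,10S,11S,12R)-9,11,12-triol
Product: 11 9,12-diacetate
Conditions: Ac2O, pyridine, DMAP (cat.), CH2Cl2, 0 °C to rt
Reagents that add atoms: acetic anhydride, CC(=O)OC(C)=O
Why: DMAP-catalysed acylation with steric differentiation, in which the two secondary alcohols become the acetates that stay to the end and the tertiary C11 hydroxyl does not react, with no stereocentre touched.

**Step 7**
Reactants: 11 9,12-diacetate
Product: 12 C2 aldehyde
Conditions: (COCl)2, DMSO, CH2Cl2, −78 to −30 °C; Et3N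
Reagents that add atoms: none
Why: Swern oxidation applied directly to a primary triethylsilyl ether, in which chlorodimethylsulfonium chloride cleaves the Si–O bond and the alkoxysulfonium salt collapses to the neopentyl aldehyde, saving a deprotection step, and C1 cannot epimerise because it is quaternary.

**Step 8**
Reactants: 12 C2 aldehyde
Product: 14 (2S)-allylic butanoate, via zinc alkoxide 13 (not isolated)
Conditions: Zn(CH=CH2)2 (3 equiv), (−)-MIB (20 mol %), toluene, −20 to 0 °C; then (n-PrCO)2O, DMAP, rt
Reagents that add atoms: divinylzinc, C=C[Zn]C=C; butanoic anhydride, CCCC(=O)OC(=O)CCC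
Why: Amino-alcohol-catalysed enantioselective vinylzinc addition followed by acylation of the zinc alkoxide in the flask, in which (−)-MIB (the ligand sense that gives Si-face addition) overrides the weak bias of the α-quaternary aldehyde and sets 2S, the organozinc leaves the acetates alone, and the alkoxide is trapped as the butanoate of the target.

**Step 9**
Reactants: 14 (2S)-allylic butanoate
Product: 16 (E)-4-oxoenal, via (Z)-4-oxoenal 15 (not isolated)
Conditions: NBS, NaHCO3, acetone/H2O (10:1), −15 °C; then pyridine, rt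
Reagents that add atoms: water, O
Why: Oxidative dearomatisation of the furan (NBS/water 2,5-addition, ring opening, pyridine-catalysed Z to E isomerisation), which unmasks the C8 ketone, the C6=C7 olefin and the C5 aldehyde in one operation, because the electron-rich furan outruns the two hindered, deactivated olefins and the open-chain E isomer is the thermodynamic one.

**Step 10**
Reactants: 16 (E)-4-oxoenal
Product: 17 (6S,7S)-epoxy aldehyde
Conditions: 35 % H2O2, (S)-2-{bis[3,5-bis(trifluoromethyl)phenyl](trimethylsilyloxy)methyl}pyrrolidine (10 mol %), CH2Cl2, rt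
Reagents that add atoms: hydrogen peroxide, OO
Why: Iminium–enamine organocatalytic epoxidation of an enal (Jørgensen type), in which the iminium ion of the C5 aldehyde directs peroxide to C7 and the enamine closes the ring, the E olefin gives the trans epoxide, and the S catalyst (the one that turns cinnamaldehyde into its (2S,3R)-epoxide) fixes both C6 and C7 by reagent control.

**Step 11**
Reactants: 17 (6S,7S)-epoxy aldehyde
Product: 18 (6R,7S)-ethynyl epoxide
Conditions: (MeO)2P(O)CHN2, t-BuOK, THF, −78 to −30 °C
Reagents that add atoms: dimethyl (diazomethyl)phosphonate, COP(=O)(OC)C=[N+]=[N-]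
Why: Seyferth–Gilbert homologation under alcohol-free conditions, so the three esters survive, the aldehyde reacts far faster than the hindered C8 ketone, the new carbon is C4, and the epoxide carbons keep their geometry (only the C6 descriptor changes).

**Step 12**
Reactants: 18 (6R,7S)-ethynyl epoxide
Product: 19 (6S,7R)-chloro 2-bromopropanoate
Conditions: 2-bromopropanoyl chloride, CoCl2 (5 mol %), CH2Cl2, 0 °C to rt
Reagents that add atoms: 2-bromopropanoyl chloride, CC(Br)C(=O)Cl
Why: CoCl2-catalysed acylative cleavage of an epoxide by an acid chloride, in which O-acylation is followed by SN2 attack of chloride at the propargylic carbon C6 (positive charge build-up at C7 is disfavoured next to the carbonyl group), giving inversion at C6 (6S) and retention at C7 (7R), that is, the anti chlorohydrin ester of the target together with the Reformatsky handle.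

**Step 13**
Reactants: 19 (6S,7R)-chloro 2-bromopropanoate
Product: 21 seco-lactone enyne, via samarium enolate 20 (not isolated)
Conditions: SmI2 (2.2 equiv, slow addition), THF, −78 °C; aq NH4Cl
Reagents that add atoms: none
Why: Intramolecular samarium Reformatsky reaction, in which SmI2 reduces the α-bromo ester much faster than the ketone or the propargylic chloride and the tethered trivalent samarium enolate adds to C8 in the rotamer with C6 and C9 antiperiplanar, which puts 8-OH cis to C6 (8R) and the C17 methyl trans to the bulky C9 branch (17R, also the thermodynamic epimer of this enolisable centre).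

**Step 14**
Reactants: 21 seco-lactone enyne
Product: 23 target CNP0114781.2, via 2-substituted butadiene 22 (not isolated)
Conditions: second-generation Hoveyda–Grubbs catalyst (10 mol %), ethene (1 atm), toluene (1 mM), 60 °C; then argon sparge, 80 °C
Reagents that add atoms: ethene, C=C
Why: Tandem ethene–alkyne cross metathesis and diene–ene ring-closing metathesis, in which Ru=CH2 turns the terminal alkyne into butadiene 22 (creating C5=C16), the unhindered vinyl end of 22 then closes onto the C3 vinyl group, and the reversible closure of a ten-membered ring trans-fused to two rings should settle on the less strained 3Z olefin without touching any stereocentre.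

**Compound list**

| No. | Name | SMILES | Role |
|---|---|---|---|
| 1 | 3-methylbenzoic acid (m-toluic acid) | Cc1cccc(c1)C(=O)O | starting material |
| 2 | dilithium dienediolate (exocyclic C1=C(OLi)2 of the 1,4-dihydro acid) | [Li]OC(O[Li])=C1C=CCC(C)=C1 | intermediate |
| 3 | (±)-1,3-dimethylcyclohexa-2,5-diene-1-carboxylic acid | OC(=O)C1(C)C=CCC(C)=C1 | intermediate |
| 4 | (±)-(1,3-dimethylcyclohexa-2,5-dien-1-yl)methanol | OCC1(C)C=CCC(C)=C1 | intermediate |
| 5 | (±)-triethylsilyl ether of 4, [(1,3-dimethylcyclohexa-2,5-dien-1-yl)methoxy]triethylsilane | CC[Si](CC)(CC)OCC1(C)C=CCC(C)=C1 | intermediate |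
| 6 | furfural (furan-2-carbaldehyde) | O=Cc1ccco1 | starting material |
| 7 | cyclohexadienyllithium (5 lithiated at the doubly allylic C12, racemic) | CC[Si](CC)(CC)OCC1(C)C=CC([Li])C(C)=C1 | intermediate |
| 8 | cyclohexadienyltitanium TADDOLate (matched 1S isomer; CpTi[(R,R)-TADDOLate] on C12, β face, syn to C15) | CC[Si](CC)(CC)OC[C@@]1(C)C=C[C@H]([Ti]2(C3C=CC=C3)OC(c3ccccc3)(c3ccccc3)[C@@H]3OC(C)(C)O[C@H]3C(c3ccccc3)(c3ccccc3)O2)C(C)=C1 | intermediate |
| 9 | (1S,9S,10S)-furyl carbinol diene, (S)-furan-2-yl[(1S,6S)-2,6-dimethyl-6-(triethylsilyloxymethyl)cyclohexa-2,4-dien-1-yl]methanol | CC[Si](CC)(CC)OC[C@@]1(C)C=CC=C(C)[C@@H]1[C@H](O)c1ccco1 | intermediate |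
| 10 | (1S,9S,10S,11S,12R)-9,11,12-triol (11-OH and 12-OH both α and cis, C20 methyl β, C13=C14 kept) | CC[Si](CC)(CC)OC[C@@]1(C)C=C[C@@H](O)[C@@](C)(O)[C@@H]1[C@H](O)c1ccco1 | intermediate |
| 11 | 9,12-diacetate (11-OH free) | CC[Si](CC)(CC)OC[C@@]1(C)C=C[C@@H](OC(C)=O)[C@@](C)(O)[C@@H]1[C@H](OC(C)=O)c1ccco1 | intermediate |
| 12 | C2 aldehyde (formyl group on quaternary 1S carbon) | O=C[C@@]1(C)C=C[C@@H](OC(C)=O)[C@@](C)(O)[C@@H]1[C@H](OC(C)=O)c1ccco1 | intermediate |
| 13 | zinc alkoxide (vinylzinc alkoxide of the 2S allylic alcohol) | C=C[C@H](O[Zn]C=C)[C@@]1(C)C=C[C@@H](OC(C)=O)[C@@](C)(O)[C@@H]1[C@H](OC(C)=O)c1ccco1 | intermediate |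
| 14 | (2S)-allylic butanoate (C2 carries vinyl and O-butanoyl) | C=C[C@H](OC(=O)CCC)[C@@]1(C)C=C[C@@H](OC(C)=O)[C@@](C)(O)[C@@H]1[C@H](OC(C)=O)c1ccco1 | intermediate |
| 15 | (Z)-4-oxoenal (C8 ketone, 6Z olefin, C5 aldehyde) | C=C[C@H](OC(=O)CCC)[C@@]1(C)C=C[C@@H](OC(C)=O)[C@@](C)(O)[C@@H]1[C@H](OC(C)=O)C(=O)/C=C\C=O | intermediate |
| 16 | (E)-4-oxoenal (6E isomer of 15) | C=C[C@H](OC(=O)CCC)[C@@]1(C)C=C[C@@H](OC(C)=O)[C@@](C)(O)[C@@H]1[C@H](OC(C)=O)C(=O)/C=C/C=O | intermediate |
| 17 | (6S,7S)-epoxy aldehyde (trans C6–C7 epoxide) | C=C[C@H](OC(=O)CCC)[C@@]1(C)C=C[C@@H](OC(C)=O)[C@@](C)(O)[C@@H]1[C@H](OC(C)=O)C(=O)[C@H]1O[C@@H]1C=O | intermediate |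
| 18 | (6R,7S)-ethynyl epoxide (same geometry as 17, C5≡C4H) | C=C[C@H](OC(=O)CCC)[C@@]1(C)C=C[C@@H](OC(C)=O)[C@@](C)(O)[C@@H]1[C@H](OC(C)=O)C(=O)[C@H]1O[C@@H]1C#C | intermediate |
| 19 | (6S,7R)-chloro 2-bromopropanoate (C8 ketone, CHBr mixture) | C=C[C@H](OC(=O)CCC)[C@@]1(C)C=C[C@@H](OC(C)=O)[C@@](C)(O)[C@@H]1[C@H](OC(C)=O)C(=O)[C@@H](OC(=O)C(C)Br)[C@@H](Cl)C#C | intermediate |
| 20 | samarium enolate (diiodosamarium enolate of the C7 propanoate) | C=C[C@H](OC(=O)CCC)[C@@]1(C)C=C[C@@H](OC(C)=O)[C@@](C)(O)[C@@H]1[C@H](OC(C)=O)C(=O)[C@@H](OC(O[Sm](I)I)=CC)[C@@H](Cl)C#C | intermediate |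
| 21 | seco-lactone enyne (1S,2S,6S,7R,8R,9S,10S,11S,12R,17R; C2 vinyl, C5 ethynyl) | C=C[C@H](OC(=O)CCC)[C@@]1(C)C=C[C@@H](OC(C)=O)[C@@](C)(O)[C@@H]1[C@H](OC(C)=O)[C@]1(O)[C@@H](C)C(=O)O[C@H]1[C@@H](Cl)C#C | intermediate |
| 22 | 2-substituted butadiene (C5(=CH2)–C4H=CH2 in place of the alkyne of 21) | C=C[C@H](OC(=O)CCC)[C@@]1(C)C=C[C@@H](OC(C)=O)[C@@](C)(O)[C@@H]1[C@H](OC(C)=O)[C@]1(O)[C@@H](C)C(=O)O[C@H]1[C@@H](Cl)C(=C)C=C | intermediate |
| 23 | target CNP0114781.2 (1S,2S,3Z,6S,7R,8R,9S,10S,11S,12R,17R) | C=C1/C=C\[C@H](OC(=O)CCC)[C@@]2(C)C=C[C@@H](OC(C)=O)[C@@](C)(O)[C@@H]2[C@H](OC(C)=O)[C@]2(O)[C@@H](C)C(=O)O[C@H]2[C@H]1Cl | target |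

**Step count and risks**
Total step count: 14. Longest linear sequence: 14 steps (1 to 23); furfural 6 enters at step 4.

The three steps most likely to fail are steps 4, 8 and 14.

Step 4. The risks are the regio- and face-selectivity next to a quaternary carbon, and the sorting of enantiomers by the chiral titanium reagent. The fallback takes the enantiomer selection out of the C–C bond formation and sets out from 3. Racemic 3 is crystallised with 1-phenylethylamine to give 1-phenylethylammonium (S)-1,3-dimethylcyclohexa-2,5-diene-1-carboxylate F1 (the amine enantiomer whose salt with the (S)-acid crystallises is the one used). Aqueous HCl frees the (S)-acid F2. LiAlH4 gives the (S)-alcohol F3 and Et3SiCl/imidazole gives the (S)-triethylsilyl ether F4. s-BuLi/TMEDA gives the (S)-cyclohexadienyllithium F5, and ClTi(OiPr)3 gives the achiral-ligand triisopropoxytitanium reagent F6. F6 adds to 6 under pure substrate control (open β face, closed chair), and the route is rejoined at 9.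

Step 8. The risks are a hindered neopentyl aldehyde and uncertain control at C2. The fallback sets C2 by ketone reduction instead of carbonyl addition and sets out from 12. A Nozaki–Hiyama–Kishi vinylation (vinyl bromide, CrCl2, NiCl2 cat., DMF) gives the C2-epimeric allylic alcohols F7. Dess–Martin periodinane gives the vinyl ketone F8. (R)-Me-CBS oxazaborolidine/BH3·SMe2 treats the tert-alkyl C1 as the large group and gives the (2S)-allylic alcohol F9. Butanoic anhydride/DMAP then brings the route back at 14.

Step 14. The risks are closing a ten-membered ring on a fully loaded substrate and the geometry of the C3=C4 olefin. The fallback closes the ring before the chloride and the lactone exist, while the chain is more flexible and the alkyne less crowded, and sets out from 18. The same ruthenium/ethene conditions give the butadienyl epoxide F10 and then the macrocyclic trans-vinyl epoxide F11. 2-Bromopropanoyl chloride/CoCl2 opens F11 at the now allylic C6 to the macrocyclic chloro 2-bromopropanoate F12. SmI2 at −78 °C closes the lactone across the ring, and the route is rejoined at 23.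

**Further compounds**
F1 | step 4 | 1-phenylethylammonium (S)-1,3-dimethylcyclohexa-2,5-diene-1-carboxylate (the structure does not show the hand of the amine) | CC([NH3+])c1ccccc1.[O-]C(=O)[C@@]1(C)C=CCC(C)=C1
F2 | step 4 | (S)-1,3-dimethylcyclohexa-2,5-diene-1-carboxylic acid | OC(=O)[C@@]1(C)C=CCC(C)=C1
F3 | step 4 | (S)-(1,3-dimethylcyclohexa-2,5-dien-1-yl)methanol | OC[C@@]1(C)C=CCC(C)=C1
F4 | step 4 | (S)-[(1,3-dimethylcyclohexa-2,5-dien-1-yl)methoxy]triethylsilane | CC[Si](CC)(CC)OC[C@@]1(C)C=CCC(C)=C1
F5 | step 4 | (S)-cyclohexadienyllithium (F4 lithiated at C12) | CC[Si](CC)(CC)OC[C@@]1(C)C=CC([Li])C(C)=C1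
F6 | step 4 | triisopropoxytitanium reagent (Ti(OiPr)3 on C12, β face) | CC[Si](CC)(CC)OC[C@@]1(C)C=C[C@H]([Ti](OC(C)C)(OC(C)C)OC(C)C)C(C)=C1
F7 | step 8 | C2-epimeric allylic alcohols | C=CC(O)[C@@]1(C)C=C[C@@H](OC(C)=O)[C@@](C)(O)[C@@H]1[C@H](OC(C)=O)c1ccco1
F8 | step 8 | vinyl ketone (C2=O) | C=CC(=O)[C@@]1(C)C=C[C@@H](OC(C)=O)[C@@](C)(O)[C@@H]1[C@H](OC(C)=O)c1ccco1
F9 | step 8 | (2S)-allylic alcohol | C=C[C@H](O)[C@@]1(C)C=C[C@@H](OC(C)=O)[C@@](C)(O)[C@@H]1[C@H](OC(C)=O)c1ccco1
F10 | step 14 | butadienyl epoxide (6R,7S) | C=C[C@H](OC(=O)CCC)[C@@]1(C)C=C[C@@H](OC(C)=O)[C@@](C)(O)[C@@H]1[C@H](OC(C)=O)C(=O)[C@H]1O[C@@H]1C(=C)C=C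
F11 | step 14 | macrocyclic trans-vinyl epoxide (3Z,6R,7S) | C=C1/C=C\[C@H](OC(=O)CCC)[C@@]2(C)C=C[C@@H](OC(C)=O)[C@@](C)(O)[C@@H]2[C@H](OC(C)=O)C(=O)[C@H]3O[C@H]13
F12 | step 14 | macrocyclic chloro 2-bromopropanoate (3Z,6S,7R) | C=C1/C=C\[C@H](OC(=O)CCC)[C@@]2(C)C=C[C@@H](OC(C)=O)[C@@](C)(O)[C@@H]2[C@H](OC(C)=O)C(=O)[C@@H](OC(=O)C(C)Br)[C@H]1Cl
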